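## Retrosynthetic overview
1. Licoricidin ⇒ close the chroman O1–C2 bond last, by intramolecular Mitsunobu etherification of a phenol onto a primary alcohol. Both arenes already exist, so the chroman is the only ring formed late.
2. The C3 stereocentre ⇒ Ru-BINAP asymmetric hydrogenation of an (E)-2,3-diarylacrylic acid, followed by LiAlH4 reduction of the acid to CH2OH.
3. The acrylic acid ⇒ Perkin condensation of an A-ring salicylaldehyde derivative with a B-ring arylacetic acid.
4. Both prenylated arenes come from directed ortho-metalation (DoM) of symmetric MOM-protected resorcinol-type arenes, so the prenyl regiochemistry is fixed by symmetry. A TMS group is a traceless C8 block on the A ring, and the B-ring CH2CO2H chain is added by NBS bromination followed by a Negishi–Reformatsky coupling.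

Assumptions: 5-methoxyresorcinol, resorcinol, BrZnCH2CO2Et and Ru(OAc)2(BINAP) are purchasable. The enantiomer of BINAP that gives the (R)-acid is fixed in a first screen. Reagents are not numbered unless they are drawn into the route. Any premature loss of the C8–TMS group is harmless, because C8–H is the desired outcome.

## Route

**Step 1**
Reactants: 1 (5-methoxybenzene-1,3-diol)
Product: 2 (1,3-bis(methoxymethoxy)-5-methoxybenzene)
Conditions: NaH, MOMCl, THF/DMF, 0 °C → rt
Reagents that add atoms: MOMCl, ClCOC
Why: Bis-phenoxide O-alkylation installs two MOM groups, which are strong ortho-directing groups for the next steps.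

**Step 2**
Reactants: 2
Product: 3 (1-methoxy-3,5-bis(methoxymethoxy)-4-(trimethylsilyl)benzene)
Conditions: n-BuLi, THF, −78 → 0 °C; then TMSCl
Reagents that add atoms: TMSCl, C[Si](C)(C)Cl
Why: DoM occurs at C4 between the two OMOM groups, the most acidic and best-coordinated site. Silylation there blocks what will become C8.

**Step 3**
Reactants: 3
Product: 4 (1-methoxy-3,5-bis(methoxymethoxy)-2-(3-methylbut-2-en-1-yl)-4-(trimethylsilyl)benzene)
Conditions: n-BuLi, THF, −78 → 0 °C; then CuI (20 mol%), prenyl bromide, −78 °C → rt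
Reagents that add atoms: prenyl bromide, CC(C)=CCBr
Why: C2 and C6 are equivalent by symmetry, each flanked by OMe and OMOM. Lithiation at one gives a single regioisomer, and the Cu-catalysed SN2 alkylation gives the linear prenyl group. This places the prenyl between OMe and O7, as required for C6.

**Step 4**
Reactants: 4
Product: 5 (2-methoxy-4,6-bis(methoxymethoxy)-3-(3-methylbut-2-en-1-yl)-5-(trimethylsilyl)benzaldehyde)
Conditions: n-BuLi, TMEDA, THF, −78 → 0 °C; then DMF
Reagents that add atoms: DMF, CN(C)C=O
Why: The only remaining C–H lies between OMe and OMOM, so DoM followed by DMF quench (formylation) is unambiguous. This carbon becomes C4a.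

**Step 5**
Reactants: 5
Product: 6 (2-hydroxy-6-methoxy-4-(methoxymethoxy)-5-(3-methylbut-2-en-1-yl)-3-(trimethylsilyl)benzaldehyde)
Conditions: MgBr2·OEt2 (2 equiv), Et2O/CH2Cl2, 0 °C → rt, short reaction time
Reagents that add atoms: none
Why: Mg chelation by the CHO and the ortho MOM oxygen cleaves that acetal selectively (chelation-controlled Lewis-acid deprotection). The ortho OMe and the non-chelated para MOM survive. This differentiates O8a from O7.

**Step 6**
Reactants: 6
Product: 7 (2-(allyloxy)-6-methoxy-4-(methoxymethoxy)-5-(3-methylbut-2-en-1-yl)-3-(trimethylsilyl)benzaldehyde)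
Conditions: allyl bromide, K2CO3, DMF, 60 °C
Reagents that add atoms: allyl bromide, C=CCBr
Why: Williamson O-allylation masks O8a with a group that is orthogonal to MOM and survives the Perkin, hydrogenation and LiAlH4 steps.

**Step 7**
Reactants: 8 (benzene-1,3-diol, resorcinol)
Product: 9 (1,3-bis(methoxymethoxy)benzene)
Conditions: NaH, MOMCl, THF/DMF, 0 °C → rt
Reagents that add atoms: MOMCl, ClCOC
Why: MOM protection gives the directing groups needed for C2 lithiation.

**Step 8**
Reactants: 9
Product: 10 (1,3-bis(methoxymethoxy)-2-(3-methylbut-2-en-1-yl)benzene)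
Conditions: n-BuLi, THF, 0 °C; then CuI (20 mol%), prenyl bromide, −78 °C → rt
Reagents that add atoms: prenyl bromide, CC(C)=CCBr
Why: DoM occurs exclusively at C2 between the two OMOM groups, and Cu-catalysed SN2 alkylation gives the linear prenyl group. This fixes the 3'-prenyl position.

**Step 9**
Reactants: 10
Product: 11 (1-bromo-2,4-bis(methoxymethoxy)-3-(3-methylbut-2-en-1-yl)benzene)
Conditions: NBS (1.0 equiv), MeCN, −20 → 0 °C, dark
Reagents that add atoms: NBS, O=C1CCC(=O)N1Br
Why: Electrophilic aromatic bromination goes ortho/para to the OMOM groups. C4 and C6 are symmetry-equivalent, so one regioisomer forms, and the electron-rich arene reacts faster than the prenyl alkene.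

**Step 10**
Reactants: 11
Product: 12 (ethyl 2-[2,4-bis(methoxymethoxy)-3-(3-methylbut-2-en-1-yl)phenyl]acetate)
Conditions: BrZnCH2CO2Et, Pd2(dba)3, Q-Phos, THF, 70 °C
Reagents that add atoms: ethyl bromozincacetate, CCOC(=O)C[Zn]Br
Why: Negishi–Reformatsky coupling of the aryl bromide with a zinc enolate builds the arylacetate without touching the MOM groups or the alkene.

**Step 11**
Reactants: 12
Product: 13 (2-[2,4-bis(methoxymethoxy)-3-(3-methylbut-2-en-1-yl)phenyl]acetic acid)
Conditions: LiOH·H2O, THF/MeOH/H2O, 50 °C; then pH 4 work-up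
Reagents that add atoms: water, O
Why: Saponification frees the acid required for the Perkin step. The MOM acetals are base-stable.

**Step 12**
Reactants: 7 (A-ring aldehyde) and 13 (B-ring arylacetic acid)
Product: 14 ((E)-2-[2,4-bis(methoxymethoxy)-3-prenylphenyl]-3-[2-(allyloxy)-6-methoxy-4-(methoxymethoxy)-5-prenyl-3-(trimethylsilyl)phenyl]acrylic acid)
Conditions: Ac2O, Et3N, 140 °C, 24 h
Reagents that add atoms: none (Ac2O only takes up the water lost)
Why: Perkin condensation gives the thermodynamic (E)-α,β-diarylacrylic acid, with the two aryl groups cis and the acid trans to the A ring. This sets up the prochiral alkene for hydrogenation.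

**Step 13**
Reactants: 14
Product: 15 ((2R)-2-[2,4-bis(methoxymethoxy)-3-prenylphenyl]-3-[2-(allyloxy)-6-methoxy-4-(methoxymethoxy)-5-prenyl-3-(trimethylsilyl)phenyl]propanoic acid)
Conditions: H2 (50 atm), Ru(OAc)2(BINAP) (2 mol%, the enantiomer that delivers the (2R)-acid), MeOH, 25 °C, 24 h
Reagents that add atoms: none (H2 only)
Why: Carboxylate-directed Noyori-type asymmetric hydrogenation sets the C3 stereocentre (R). The isolated prenyl and allyl alkenes lack a directing group and are not reduced by this catalyst.

**Step 14**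
Reactants: 15
Product: 16 ((2R)-2-[2,4-bis(methoxymethoxy)-3-prenylphenyl]-3-[2-(allyloxy)-6-methoxy-4-(methoxymethoxy)-5-prenyl-3-(trimethylsilyl)phenyl]propan-1-ol)
Conditions: LiAlH4, THF, 0 °C → rt
Reagents that add atoms: none (hydride only)
Why: LiAlH4 reduces the carboxylic acid without hydroborating the prenyl alkenes, which BH3 would do. MOM, allyl and aryl-TMS groups are inert, and the stereocentre is untouched.

**Step 15**
Reactants: 16
Product: 17 ((2R)-2-[2,4-bis(methoxymethoxy)-3-prenylphenyl]-3-[2-hydroxy-6-methoxy-4-(methoxymethoxy)-5-prenyl-3-(trimethylsilyl)phenyl]propan-1-ol)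
Conditions: Pd(PPh3)4 (5 mol%), K2CO3, MeOH, rt
Reagents that add atoms: none (the allyl group is lost)
Why: Pd(0) π-allyl (Tsuji–Trost) deallylation cleaves only the aryl allyl ether, leaving the C-prenyl groups, MOM groups and primary alcohol intact. Only one phenol is then free.

**Step 16**
Reactants: 17
Product: 18 ((3R)-3-[2,4-bis(methoxymethoxy)-3-prenylphenyl]-5-methoxy-7-(methoxymethoxy)-6-prenyl-8-(trimethylsilyl)chromane)
Conditions: PPh3, DIAD, THF, 0 °C → rt, 0.01 M
Reagents that add atoms: none
Why: Intramolecular Mitsunobu etherification closes the six-membered chroman. The reacting carbon is the primary CH2, not the stereocentre, so C3 is preserved. The B-ring O2' is MOM-protected, so no dihydrobenzofuran can form.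

**Step 17**
Reactants: 18
Product: 19 (licoricidin)
Conditions: 2 M HCl, THF/MeOH (1:1), 45 °C
Reagents that add atoms: none (only H is added)
Why: Acidolysis removes the three aryl MOM acetals, and ipso-protodesilylation of the very electron-rich aryl–TMS bond gives C8–H. C3 is a non-acidic benzylic C–H and does not epimerise.

## Compound list
1 | 5-methoxybenzene-1,3-diol | COc1cc(O)cc(O)c1 | starting material
2 | 1,3-bis(methoxymethoxy)-5-methoxybenzene | COCOc1cc(OC)cc(OCOC)c1 | intermediate
3 | 1-methoxy-3,5-bis(methoxymethoxy)-4-(trimethylsilyl)benzene | COCOc1cc(OC)cc(OCOC)c1[Si](C)(C)C | intermediate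
4 | 1-methoxy-3,5-bis(methoxymethoxy)-2-prenyl-4-(trimethylsilyl)benzene | COc1cc(OCOC)c([Si](C)(C)C)c(OCOC)c1CC=C(C)C | intermediate
5 | 2-methoxy-4,6-bis(methoxymethoxy)-3-prenyl-5-(trimethylsilyl)benzaldehyde | COc1c(C=O)c(OCOC)c([Si](C)(C)C)c(OCOC)c1CC=C(C)C | intermediate
6 | 2-hydroxy-6-methoxy-4-(methoxymethoxy)-5-prenyl-3-(trimethylsilyl)benzaldehyde | COc1c(C=O)c(O)c([Si](C)(C)C)c(OCOC)c1CC=C(C)C | intermediate
7 | 2-(allyloxy)-6-methoxy-4-(methoxymethoxy)-5-prenyl-3-(trimethylsilyl)benzaldehyde | COc1c(C=O)c(OCC=C)c([Si](C)(C)C)c(OCOC)c1CC=C(C)C | intermediate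
8 | benzene-1,3-diol | Oc1cccc(O)c1 | starting material
9 | 1,3-bis(methoxymethoxy)benzene | COCOc1cccc(OCOC)c1 | intermediate
10 | 1,3-bis(methoxymethoxy)-2-prenylbenzene | COCOc1cccc(OCOC)c1CC=C(C)C | intermediate
11 | 1-bromo-2,4-bis(methoxymethoxy)-3-prenylbenzene | COCOc1ccc(Br)c(OCOC)c1CC=C(C)C | intermediate
12 | ethyl 2-[2,4-bis(methoxymethoxy)-3-prenylphenyl]acetate | CCOC(=O)Cc1ccc(OCOC)c(CC=C(C)C)c1OCOC | intermediate
13 | 2-[2,4-bis(methoxymethoxy)-3-prenylphenyl]acetic acid | OC(=O)Cc1ccc(OCOC)c(CC=C(C)C)c1OCOC | intermediate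
14 | (E)-2,3-diarylacrylic acid | OC(=O)/C(=C/c1c(OC)c(CC=C(C)C)c(OCOC)c([Si](C)(C)C)c1OCC=C)c1ccc(OCOC)c(CC=C(C)C)c1OCOC | intermediate
15 | (2R)-2,3-diarylpropanoic acid | OC(=O)[C@@H](c1ccc(OCOC)c(CC=C(C)C)c1OCOC)Cc1c(OC)c(CC=C(C)C)c(OCOC)c([Si](C)(C)C)c1OCC=C | intermediate
16 | (2R)-2,3-diarylpropan-1-ol, O-allyl | OC[C@@H](c1ccc(OCOC)c(CC=C(C)C)c1OCOC)Cc1c(OC)c(CC=C(C)C)c(OCOC)c([Si](C)(C)C)c1OCC=C | intermediate
17 | (2R)-2,3-diarylpropan-1-ol, free phenol | OC[C@@H](c1ccc(OCOC)c(CC=C(C)C)c1OCOC)Cc1c(OC)c(CC=C(C)C)c(OCOC)c([Si](C)(C)C)c1O | intermediate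
18 | (3R)-protected chroman | COc1c(CC=C(C)C)c(OCOC)c([Si](C)(C)C)c2c1C[C@H](c1ccc(OCOC)c(CC=C(C)C)c1OCOC)CO2 | intermediate
19 | licoricidin | COc1c(CC=C(C)C)c(O)cc2c1C[C@H](c1ccc(O)c(CC=C(C)C)c1O)CO2 | target

## Totals
Total steps: 17. Longest linear sequence: 12 (steps 1–6 on the A ring, then steps 12–17).

## Three steps most likely to fail
1. **Step 13 (asymmetric hydrogenation).** The tri-substituted acid is very hindered, so conversion or ee may be low, and the allyl ether could be partly reduced. Fallback, a different approach: convert acid 13 to its (R)-4-benzyloxazolidin-2-one imide and alkylate it (Evans) with the A-ring benzylic bromide made from 7 (NaBH4, then PBr3). Remove the auxiliary with LiBH4 to reach alcohol 16 directly.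
2. **Step 12 (Perkin).** The A-ring aldehyde is di-ortho-substituted and very electron-rich, so conversion may be poor. Fallback: use an aldol route. Add the lithium enolate of ester 12 to 7, dehydrate (MsCl, Et3N, then DBU), and saponify to give the same acid 14.
3. **Step 5 (chelation-controlled MOM cleavage).** Over-cleavage of the para MOM or the ortho OMe would give mixtures. Fallback: desymmetrise at the start instead. Mono-allylate 1, MOM-protect the other OH, and run the same DoM sequence (TMS block, prenyl, CHO), relying on OMOM out-directing OAllyl. This removes steps 5 and 6 but trades them for a directing-group competition at the prenylation and formylation steps.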